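**Retrosynthetic overview**

1. Target 27 ⇐ bis-MOM ether 26 ⇐ (key) one-pot Mannich / ortho-quinone methide / [4+2] annulation of phenol 23 with one CH2 unit and isobutene, which closes the ring-A dihydropyran (O5–C5–C6 + CH2 + C4H8) last.
2. Enabling feature: in 23, C6 is the only unsubstituted carbon of ring A. It lies between the free 5-OH (chelated to C4=O) and the MOM-capped O7, and C8 carries the prenyl group. Aminomethylation can therefore only occur at C6, and the quinone methide can only be drawn through O5=C5–C6=CH2, the heterodiene that takes up isobutene.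
3. 23 ⇐ Eu(III) para-Claisen–Cope shift of 5-O-prenyl ether 20 ⇐ diol 18 (7-O-MOM, then 5-O-prenyl); 18 ⇐ DDQ dehydrogenative C2–O2′ closure (furan ring) of 2′-hydroxyisoflavone 17.
4. 17 ⇐ Suzuki–Miyaura coupling of 3-iodochromone 15 (from phloroacetophenone 12) with chromanyl boronate 11 (from protocatechualdehyde 1 by propargyl Claisen/chromene formation, hydrogenation, Dakin oxidation, bromination, borylation).
5. Ring order: ring-B pyran (step 3, saturated in step 4) → γ-pyrone (step 11) → furan (step 14) → ring-A dihydropyran (step 18).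

Key step: step 18

Remark: the target has no stereocentre and no configured double bond, so no stereocontrol is needed and the route gives the single compound drawn. Locants follow isoflavone usage (O1, C2–C8a for the chromone; primed locants for ring B). "Coumaronochromone" means 11H-benzofuro[2,3-b]chromen-11-one, i.e. an isoflavone with a C2–O–C2′ bridge. "B-chroman" means the 2,2-dimethyl-3,4-dihydro-2H-pyran fused at C3′ (CH2) and C4′ (O).

**Route**

Step 1
Reactants: 1 3,4-dihydroxybenzaldehyde
Product: 2 3-hydroxy-4-(methoxymethoxy)benzaldehyde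
Conditions: MOMCl (1.05 equiv), K2CO3, acetone, 0 °C to rt
Reagents that add atoms: chloromethyl methyl ether (MOMCl) COCCl
Why: The 4-OH is para to the formyl group and is the more acidic phenol, so with one equivalent of weak base only its phenoxide forms and is O-alkylated (Williamson-type etherification).

Step 2
Reactants: 2 3-hydroxy-4-(methoxymethoxy)benzaldehyde
Product: 3 4-(methoxymethoxy)-3-[(2-methylbut-3-yn-2-yl)oxy]benzaldehyde
Conditions: 3-chloro-3-methylbut-1-yne, K2CO3, KI (cat.), CuI (cat.), acetone, 60 °C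
Reagents that add atoms: 3-chloro-3-methylbut-1-yne CC(C)(Cl)C#C
Why: Copper-assisted O-alkylation of a phenoxide with the tertiary propargylic chloride is the standard entry to aryl 1,1-dimethylpropargyl ethers.

Step 3
Reactants: 3 4-(methoxymethoxy)-3-[(2-methylbut-3-yn-2-yl)oxy]benzaldehyde
Product: 5 8-(methoxymethoxy)-2,2-dimethyl-2H-chromene-5-carbaldehyde, via allenylphenol 4 (not isolated)
Conditions: N,N-diethylaniline, 180 °C
Reagents that add atoms: none
Why: The aromatic propargyl Claisen rearrangement can only go to C2 (the other ortho carbon carries OMOM), and the allenylphenol 4 closes to the 2,2-dimethylchromene by 1,5-hydrogen shift and 6π-oxa-electrocyclisation.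

Step 4
Reactants: 5 8-(methoxymethoxy)-2,2-dimethyl-2H-chromene-5-carbaldehyde
Product: 6 8-(methoxymethoxy)-2,2-dimethylchromane-5-carbaldehyde
Conditions: H2 (1 atm), 10% Pd/C, EtOAc, rt
Reagents that add atoms: none
Why: Catalytic hydrogenation of the styrene-type C3=C4 bond is much faster than reduction of the electron-rich aryl aldehyde, and the MOM ether is inert.

Step 5
Reactants: 6 8-(methoxymethoxy)-2,2-dimethylchromane-5-carbaldehyde
Product: 8 8-(methoxymethoxy)-2,2-dimethylchroman-5-ol, via aryl formate 7 (not isolated)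
Conditions: mCPBA, CH2Cl2, 0 °C to rt; aq. NaHCO3 wash; then K2CO3 (cat.), MeOH, rt
Reagents that add atoms: 3-chloroperoxybenzoic acid (mCPBA) OOC(=O)c1cccc(Cl)c1
Why: Baeyer–Villiger (Dakin-type) oxidation, in which the electron-rich aryl group (para-OMOM, ortho-alkyl) migrates in preference to hydrogen, followed by methanolysis of formate 7.

Step 6
Reactants: 8 8-(methoxymethoxy)-2,2-dimethylchroman-5-ol
Product: 9 6-bromo-8-(methoxymethoxy)-2,2-dimethylchroman-5-ol
Conditions: NBS (1.0 equiv), MeCN, −20 °C to 0 °C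
Reagents that add atoms: N-bromosuccinimide O=C1CCC(=O)N1Br
Why: Electrophilic bromination goes ortho to the free phenol at C6, which is also para to the ring oxygen, while the para position (C8) is blocked and C7 is activated only by OMOM.

Step 7
Reactants: 9 6-bromo-8-(methoxymethoxy)-2,2-dimethylchroman-5-ol
Product: 10 5-(benzyloxy)-6-bromo-8-(methoxymethoxy)-2,2-dimethylchromane
Conditions: BnBr, K2CO3, DMF, rt
Reagents that add atoms: benzyl bromide BrCc1ccccc1
Why: Williamson etherification masks the future 2′-OH as a benzyl ether that is cleaved together with the ring-A benzyl ethers in step 13.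

Step 8
Reactants: 10 5-(benzyloxy)-6-bromo-8-(methoxymethoxy)-2,2-dimethylchromane
Product: 11 2-[5-(benzyloxy)-8-(methoxymethoxy)-2,2-dimethylchroman-6-yl]-4,4,5,5-tetramethyl-1,3,2-dioxaborolane
Conditions: B2pin2, Pd(dppf)Cl2 (cat.), KOAc, 1,4-dioxane, 90 °C
Reagents that add atoms: bis(pinacolato)diboron CC1(C)OB(OC1(C)C)B1OC(C)(C)C(C)(C)O1
Why: Miyaura borylation of an electron-rich, mono-ortho-substituted aryl bromide; benzyl and MOM ethers are inert.

Step 9
Reactants: 12 2,4,6-trihydroxyacetophenone
Product: 13 1-[2,4-bis(benzyloxy)-6-hydroxyphenyl]ethan-1-one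
Conditions: BnBr (2.1 equiv), K2CO3, DMF, rt
Reagents that add atoms: benzyl bromide BrCc1ccccc1
Why: Williamson etherification stops at the dibenzyl ether because the last ortho hydroxyl is hydrogen-bonded to the acetyl carbonyl and is the least nucleophilic.

Step 10
Reactants: 13 1-[2,4-bis(benzyloxy)-6-hydroxyphenyl]ethan-1-one
Product: 14 (E)-1-[2,4-bis(benzyloxy)-6-hydroxyphenyl]-3-(dimethylamino)prop-2-en-1-one
Conditions: DMF-DMA, toluene, 95 °C
Reagents that add atoms: N,N-dimethylformamide dimethyl acetal COC(OC)N(C)C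
Why: Condensation of the methyl ketone with the amide acetal gives the enaminone as the thermodynamically preferred E isomer.

Step 11
Reactants: 14 (E)-1-[2,4-bis(benzyloxy)-6-hydroxyphenyl]-3-(dimethylamino)prop-2-en-1-one
Product: 15 5,7-bis(benzyloxy)-3-iodo-4H-chromen-4-one
Conditions: I2, MeOH, rt
Reagents that add atoms: iodine II
Why: Iodine-mediated cyclisation of an o-hydroxyaryl enaminone (α-iodination, addition of the phenol to the iminium carbon, loss of dimethylamine) is the standard 3-iodochromone synthesis.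

Step 12
Reactants: 15 5,7-bis(benzyloxy)-3-iodo-4H-chromen-4-one; 11 the chromanyl boronate
Product: 16 5,7-bis(benzyloxy)-3-[5-(benzyloxy)-8-(methoxymethoxy)-2,2-dimethylchroman-6-yl]-4H-chromen-4-one
Conditions: Pd(dppf)Cl2 (5 mol%), 2 M aq. Na2CO3, DME, 80 °C
Reagents that add atoms: none
Why: Suzuki–Miyaura coupling of a 3-iodochromone with an arylboronate is the standard isoflavone construction and tolerates one ortho-alkoxy group.

Step 13
Reactants: 16 the tribenzyl isoflavone
Product: 17 5,7-dihydroxy-3-[5-hydroxy-8-(methoxymethoxy)-2,2-dimethylchroman-6-yl]-4H-chromen-4-one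
Conditions: H2 (1 atm), 10% Pd/C, EtOAc–THF, rt
Reagents that add atoms: none
Why: Hydrogenolysis cleaves the three benzyl ethers while the MOM ether, the chroman and the vinylogous-ester C2=C3 bond of the chromone survive, and no prenyl group is yet present.

Step 14
Reactants: 17 the 2′-hydroxyisoflavone
Product: 18 5,7-dihydroxy-5′-(methoxymethoxy)coumaronochromone carrying the B-chroman
Conditions: DDQ (1.2 equiv), 1,4-dioxane, rt to 60 °C
Reagents that add atoms: none
Why: DDQ-mediated dehydrogenative C2–O2′ cyclisation is the established closure of 2′-hydroxyisoflavones to coumaronochromones, and the MOM cap on O5′ keeps ring B from being oxidised to a para-quinone.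

Step 15
Reactants: 18 the 5,7-diol
Product: 19 5-hydroxy-7,5′-bis(methoxymethoxy)coumaronochromone carrying the B-chroman
Conditions: MOMCl (1.1 equiv), K2CO3, acetone, 0 °C to rt
Reagents that add atoms: chloromethyl methyl ether (MOMCl) COCCl
Why: The 7-OH (vinylogous acid, para to C4=O) is far more acidic and nucleophilic than the 5-OH chelated to C4=O, so one equivalent of MOMCl alkylates O7 only.

Step 16
Reactants: 19 the 5-hydroxy-7-O-MOM compound
Product: 20 5-[(3-methylbut-2-en-1-yl)oxy]-7,5′-bis(methoxymethoxy)coumaronochromone carrying the B-chroman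
Conditions: prenyl bromide, K2CO3, acetone, reflux
Reagents that add atoms: 1-bromo-3-methylbut-2-ene (prenyl bromide) CC(C)=CCBr
Why: Williamson O-alkylation of the only remaining hydroxyl, the chelated 5-OH, which reacts at reflux with the reactive allylic bromide.

Step 17
Reactants: 20 the 5-O-prenyl ether
Product: 23 5-hydroxy-8-(3-methylbut-2-en-1-yl)-7,5′-bis(methoxymethoxy)coumaronochromone carrying the B-chroman, via ortho-dienone 21 (not isolated), via para-dienone 22 (not isolated)
Conditions: Eu(fod)3 (10 mol%), CHCl3, 60 °C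
Reagents that add atoms: none
Why: In this Eu(III)-catalysed para-Claisen–Cope rearrangement, chelation at O5/C4=O accelerates the [3,3] shift to C6 (21), a Cope [3,3] shift carries the unit on to C8 as a normal prenyl group (22), and enolisation restores the chelated 5-OH, as known for 5-O-prenyl flavones and isoflavones.

Step 18
Reactants: 23 the 5-hydroxy-8-prenyl-7-O-MOM compound
Product: 26 7,5′-bis(methoxymethyl) ether of the target, via Mannich base hydroiodide 24 (not isolated), via ortho-quinone methide 25 (not isolated)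
Conditions: Me2N+=CH2 I− (1.2 equiv), MeCN, 60 °C; then isobutene (excess, condensed in), sealed tube, 130 °C
Reagents that add atoms: N,N-dimethylmethyleneiminium iodide (Eschenmoser's salt) C=[N+](C)C.[I-]; 2-methylpropene (isobutene) CC(C)=C
Why: The iminium salt aminomethylates C6, the only free and most electron-rich carbon of ring A (Mannich reaction); on heating, ammonium salt 24 loses dimethylammonium iodide to give ortho-quinone methide 25 (C5=O, C6=CH2), whose O5=C5–C6=CH2 heterodiene adds isobutene in an inverse-electron-demand hetero-Diels–Alder reaction that restores aromatic ring A. The closest known reaction type is the thermal generation of ortho-quinone methides from phenolic Mannich bases (including those of hydroxychromones and isoflavones) and their [4+2] capture by alkenes to give chromans, i.e. the three-component phenol/formaldehyde-equivalent/alkene chroman synthesis. The dihydropyran ring is closed by an intermolecular, asynchronous [4+2] cycloaddition that forms the CH2–CH2 bond and the O5–CMe2 bond in one event, so that with the C6–CH2 bond of the Mannich stage three ring bonds arise in this flask; no stereocentre is created. Orientation follows polarity: the nucleophilic CH2 terminus of isobutene bonds to the electrophilic exocyclic methylene and O5 bonds to the carbon that becomes tertiary, so only the 2,2-dimethyl isomer can form. Site selectivity is built into 23: C8 is blocked by the prenyl group, O7 is capped as a MOM ether so the quinone methide can only involve O5, and the amine leaves as its non-nucleophilic ammonium salt so it cannot attack the C2 ketene-acetal carbon of the coumaronochromone. Chemoselectivity over the 8-prenyl double bond rests on the large excess of the less hindered 1,1-disubstituted alkene and on the fact that the prenyl group cannot reach the C6 methylene intramolecularly.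

Step 19
Reactants: 26 the bis-MOM ether
Product: 27 target CNP0081329.0
Conditions: HCl (1.25 M in MeOH), THF, 40 °C
Reagents that add atoms: none
Why: Acid-catalysed methanolysis of the two MOM acetals under dilute, mild conditions, which are the usual ones for leaving ortho-prenyl phenols and aryl tert-alkyl chroman ethers untouched.

**Compound list**

1 | 3,4-dihydroxybenzaldehyde | O=Cc1ccc(O)c(O)c1 | starting material
2 | 3-hydroxy-4-(methoxymethoxy)benzaldehyde | COCOc1ccc(C=O)cc1O | intermediate
3 | 4-(methoxymethoxy)-3-[(2-methylbut-3-yn-2-yl)oxy]benzaldehyde | COCOc1ccc(C=O)cc1OC(C)(C)C#C | intermediate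
4 | 3-hydroxy-4-(methoxymethoxy)-2-(3-methylbuta-1,2-dien-1-yl)benzaldehyde (allenylphenol) | COCOc1ccc(C=O)c(C=C=C(C)C)c1O | intermediate (not isolated)
5 | 8-(methoxymethoxy)-2,2-dimethyl-2H-chromene-5-carbaldehyde | COCOc1ccc(C=O)c2c1OC(C)(C)C=C2 | intermediate
6 | 8-(methoxymethoxy)-2,2-dimethylchromane-5-carbaldehyde | COCOc1ccc(C=O)c2c1OC(C)(C)CC2 | intermediate
7 | 8-(methoxymethoxy)-2,2-dimethylchroman-5-yl formate | COCOc1ccc(OC=O)c2c1OC(C)(C)CC2 | intermediate (not isolated)
8 | 8-(methoxymethoxy)-2,2-dimethylchroman-5-ol | COCOc1ccc(O)c2c1OC(C)(C)CC2 | intermediate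
9 | 6-bromo-8-(methoxymethoxy)-2,2-dimethylchroman-5-ol | COCOc1cc(Br)c(O)c2c1OC(C)(C)CC2 | intermediate
10 | 5-(benzyloxy)-6-bromo-8-(methoxymethoxy)-2,2-dimethylchromane | COCOc1cc(Br)c(OCc2ccccc2)c2c1OC(C)(C)CC2 | intermediate
11 | 2-[5-(benzyloxy)-8-(methoxymethoxy)-2,2-dimethylchroman-6-yl]-4,4,5,5-tetramethyl-1,3,2-dioxaborolane | COCOc1cc(B2OC(C)(C)C(C)(C)O2)c(OCc2ccccc2)c2c1OC(C)(C)CC2 | intermediate
12 | 2,4,6-trihydroxyacetophenone | CC(=O)c1c(O)cc(O)cc1O | starting material
13 | 1-[2,4-bis(benzyloxy)-6-hydroxyphenyl]ethan-1-one | CC(=O)c1c(O)cc(OCc2ccccc2)cc1OCc1ccccc1 | intermediate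
14 | (E)-1-[2,4-bis(benzyloxy)-6-hydroxyphenyl]-3-(dimethylamino)prop-2-en-1-one | CN(C)/C=C/C(=O)c1c(O)cc(OCc2ccccc2)cc1OCc1ccccc1 | intermediate
15 | 5,7-bis(benzyloxy)-3-iodo-4H-chromen-4-one | O=c1c(I)coc2cc(OCc3ccccc3)cc(OCc3ccccc3)c12 | intermediate
16 | 5,7-bis(benzyloxy)-3-[5-(benzyloxy)-8-(methoxymethoxy)-2,2-dimethylchroman-6-yl]-4H-chromen-4-one | O=c1c(-c2cc(OCOC)c3OC(C)(C)CCc3c2OCc2ccccc2)coc2cc(OCc3ccccc3)cc(OCc3ccccc3)c12 | intermediate
17 | 5,7-dihydroxy-3-[5-hydroxy-8-(methoxymethoxy)-2,2-dimethylchroman-6-yl]-4H-chromen-4-one | O=c1c(-c2cc(OCOC)c3OC(C)(C)CCc3c2O)coc2cc(O)cc(O)c12 | intermediate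
18 | 5,7-dihydroxy-5′-(methoxymethoxy)coumaronochromone with B-chroman | Oc1cc(O)c2c(=O)c3c(oc2c1)oc1c4CCC(C)(C)Oc4c(OCOC)cc31 | intermediate
19 | 5-hydroxy-7,5′-bis(methoxymethoxy)coumaronochromone with B-chroman | COCOc1cc(O)c2c(=O)c3c(oc2c1)oc1c4CCC(C)(C)Oc4c(OCOC)cc31 | intermediate
20 | 5-(prenyloxy)-7,5′-bis(methoxymethoxy)coumaronochromone with B-chroman | COCOc1cc(OCC=C(C)C)c2c(=O)c3c(oc2c1)oc1c4CCC(C)(C)Oc4c(OCOC)cc31 | intermediate
21 | ortho-dienone: 6-(2-methylbut-3-en-2-yl)-5-oxo-5,6-dihydro tautomer of ring A (C6 sp3, racemic, transient) | COCOC1=CC2=C(C(=O)C1C(C)(C)C=C)C(=O)c1c(O2)oc2c3CCC(C)(C)Oc3c(OCOC)cc12 | intermediate (not isolated)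
22 | para-dienone: 8-prenyl-5-oxo-5,8-dihydro tautomer of ring A (C8 sp3, racemic, transient) | COCOC1=CC(=O)C2=C(C1CC=C(C)C)Oc1oc3c4CCC(C)(C)Oc4c(OCOC)cc3c1C2=O | intermediate (not isolated)
23 | 5-hydroxy-8-prenyl-7,5′-bis(methoxymethoxy)coumaronochromone with B-chroman | COCOc1cc(O)c2c(=O)c3c(oc2c1CC=C(C)C)oc1c4CCC(C)(C)Oc4c(OCOC)cc31 | intermediate
24 | 6-[(dimethylammonio)methyl] derivative of 23, iodide salt (Mannich base hydroiodide) | COCOc1c(C[NH+](C)C)c(O)c2c(=O)c3c(oc2c1CC=C(C)C)oc1c4CCC(C)(C)Oc4c(OCOC)cc31.[I-] | intermediate (not isolated)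
25 | ortho-quinone methide: 6-methylidene-5-oxo form of ring A of 23 | COCOC1=C(CC=C(C)C)C2=C(C(=O)C1=C)C(=O)c1c(O2)oc2c3CCC(C)(C)Oc3c(OCOC)cc12 | intermediate (not isolated)
26 | 7,5′-bis(methoxymethyl) ether of the target | CC(C)=CCc1c(OCOC)c2CCC(C)(C)Oc2c2c(=O)c3c(oc12)oc1c4CCC(C)(C)Oc4c(OCOC)cc31 | intermediate
27 | CNP0081329.0: 7,5′-dihydroxy-8-prenylcoumaronochromone with 2,2-dimethyldihydropyran rings fused at C5(O)/C6 and C4′(O)/C3′ | CC(C)=CCc1c(O)c2c(c3c(=O)c4c(oc13)oc1c3c(c(O)cc14)OC(C)(C)CC3)OC(C)(C)CC2 | target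

**Step count**

Total: 19 steps. Longest linear sequence: 16 steps (steps 1–8, then 12–19).

**Steps most likely to fail, with fallbacks**

Step 18. The quinone methide may be consumed by self-condensation or by re-addition of iodide or amine faster than the unactivated alkene intercepts it, or aminomethylation at the crowded C6 may stall. The fallback replaces the cycloaddition by a prenyl shift and hydroalkoxylation; it sets out from 23 and returns at 26. The 5-OH of 23 is O-alkylated (prenyl bromide, K2CO3, acetone, reflux) to the 5-O-prenyl 8-C-prenyl ether F1. Montmorillonite K10 in dry CH2Cl2 (0 °C to rt) then induces the acid-clay [1,3] O→C prenyl shift to C6, the only free ring-A carbon, to give the 6,8-diprenyl-5-phenol F2. Amberlyst 15 in CH2Cl2 at rt adds the 5-OH across the 6-prenyl double bond (Markovnikov, 6-endo hydroalkoxylation) to give 26; with O7 capped, only the 6-prenyl group has a neighbouring free hydroxyl.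

Step 14. DDQ may oxidise the electron-rich hydroquinone-monoether ring B, or the free phloroglucinol ring A, faster than it effects the dehydrogenative C2–O closure. The fallback is a non-oxidative closure by addition–elimination at C2; it sets out from 13 and 11 and returns at 18. Compound 13 is condensed with CS2 (t-BuOK, THF) to 5,7-bis(benzyloxy)-4-hydroxy-2H-chromene-2-thione F3. This is S-methylated (MeI, K2CO3, acetone) to 5,7-bis(benzyloxy)-2-(methylsulfanyl)chromone F4 and iodinated at C3 (NIS, cat. TFA, MeCN) to the 3-iodo-2-(methylsulfanyl)chromone F5. Suzuki–Miyaura coupling of F5 with 11 gives the 2-(methylsulfanyl)isoflavone F6, and mCPBA oxidation gives the 2-(methylsulfonyl)isoflavone F7. Hydrogenolysis (H2, Pd/C) gives the triphenol sulfone F8, and K2CO3 in DMF lets the 2′-phenoxide displace methanesulfinate at C2 to give 18.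

Step 17. The ortho-dienone may enolise before the Cope shift (giving the 6-(1,1-dimethylallyl) isomer), or the Lewis acid may cleave the allyl ether. The fallback installs the prenyl group by allyl Claisen rearrangement and metathesis; it sets out from 18 and returns at 23. Allyl bromide/K2CO3/acetone gives the 7-O-allyl ether F9. Thermal aromatic Claisen rearrangement (N,N-diethylaniline, 190 °C) delivers the allyl group to C8, the usual site for 5-hydroxy-7-allyloxychromones, giving the 8-allyl-5,7-diol F10. Cross-metathesis with 2-methylbut-2-ene (second-generation Ru benzylidene catalyst, CH2Cl2, 40 °C) gives the 8-prenyl-5,7-diol F11. Selective 7-O-MOM protection as in step 15 then gives 23.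

**Further compounds**

F1 | step 18 | 5-O-prenyl ether of 23 | COCOc1cc(OCC=C(C)C)c2c(=O)c3c(oc2c1CC=C(C)C)oc1c4CCC(C)(C)Oc4c(OCOC)cc31
F2 | step 18 | 6,8-diprenyl-5-hydroxy-7,5′-bis(methoxymethoxy)coumaronochromone with B-chroman | COCOc1c(CC=C(C)C)c(O)c2c(=O)c3c(oc2c1CC=C(C)C)oc1c4CCC(C)(C)Oc4c(OCOC)cc31
F3 | step 14 | 5,7-bis(benzyloxy)-4-hydroxy-2H-chromene-2-thione | Oc1cc(=S)oc2cc(OCc3ccccc3)cc(OCc3ccccc3)c12
F4 | step 14 | 5,7-bis(benzyloxy)-2-(methylsulfanyl)-4H-chromen-4-one | CSc1cc(=O)c2c(OCc3ccccc3)cc(OCc3ccccc3)cc2o1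
F5 | step 14 | 5,7-bis(benzyloxy)-3-iodo-2-(methylsulfanyl)-4H-chromen-4-one | CSc1oc2cc(OCc3ccccc3)cc(OCc3ccccc3)c2c(=O)c1I
F6 | step 14 | 2-(methylsulfanyl) analogue of isoflavone 16 | CSc1oc2cc(OCc3ccccc3)cc(OCc3ccccc3)c2c(=O)c1-c1cc(OCOC)c2OC(C)(C)CCc2c1OCc1ccccc1
F7 | step 14 | 2-(methylsulfonyl) analogue of isoflavone 16 | CS(=O)(=O)c1oc2cc(OCc3ccccc3)cc(OCc3ccccc3)c2c(=O)c1-c1cc(OCOC)c2OC(C)(C)CCc2c1OCc1ccccc1
F8 | step 14 | 2-(methylsulfonyl) analogue of triol 17 | CS(=O)(=O)c1oc2cc(O)cc(O)c2c(=O)c1-c1cc(OCOC)c2OC(C)(C)CCc2c1O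
F9 | step 17 | 7-O-allyl ether of 18 | C=CCOc1cc(O)c2c(=O)c3c(oc2c1)oc1c4CCC(C)(C)Oc4c(OCOC)cc31
F10 | step 17 | 8-allyl derivative of 18 | C=CCc1c(O)cc(O)c2c(=O)c3c(oc12)oc1c4CCC(C)(C)Oc4c(OCOC)cc31
F11 | step 17 | 8-prenyl derivative of 18 | CC(C)=CCc1c(O)cc(O)c2c(=O)c3c(oc12)oc1c4CCC(C)(C)Oc4c(OCOC)cc31
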